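Everything rests on cutting the tetrahydrofuran ring between C3 and C4. Both carbons bear a hydroxymethyl group and are flanked by the benzylic carbons C2 and C5, which O1 already ties together; the C3–C4 bond can thus be introduced as the endocyclic alkene of a 2,5-dihydrofuran. In one operation, ring-closing metathesis of two 1,1-disubstituted alkenes closes the five-membered ring and creates the last skeletal bond. The substrate is a meso bis[1-aryl-2-(silyloxymethyl)allyl] ether, built regiospecifically from two Morita–Baylis–Hillman units; its R,S configuration becomes the cis-2,5 relation, and hydrogenation anti to both aryl groups then sets C3 and C4 all-cis.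

Key step: step 6

Remark: the SMILES is read as the meso all-cis tetrahydrofuran (both aryl groups and both hydroxymethyl groups on one ring face), so racemic intermediates are used and only relative configuration has to be controlled; in the fallback to step 3 the slow-reacting enantiomer of the lipase resolution is drawn as (S), either enantiomer being usable because the ether is meso.

Step 1
Reactants: 1 syringaldehyde (4-hydroxy-3,5-dimethoxybenzaldehyde)
Product: 2 3,5-dimethoxy-4-(triisopropylsilyloxy)benzaldehyde
Conditions: TIPSCl, imidazole, DMF, rt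
Reagents that add atoms: triisopropylsilyl chloride (TIPSCl), CC(C)[Si](Cl)(C(C)C)C(C)C
Why: Silylation of the phenol (substitution at silicon, imidazole as base) removes the acidic OH before the amine- and alkoxide-mediated steps, the triisopropylsilyl group being chosen because it should resist DABCO/MeOH and alkoxides yet fall to fluoride at the end; no stereocentre is involved.

Step 2
Reactants: 2 3,5-dimethoxy-4-(triisopropylsilyloxy)benzaldehyde; 3 methyl acrylate (excess)
Product: 4 racemic methyl 2-{hydroxy[3,5-dimethoxy-4-(triisopropylsilyloxy)phenyl]methyl}prop-2-enoate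
Conditions: DABCO (1 equiv), MeOH, rt, several days
Reagents that add atoms: none
Why: Morita–Baylis–Hillman reaction, in which DABCO adds to the acrylate, the zwitterionic enolate attacks the aldehyde (kept reactive enough by the inductively withdrawing 3,5-methoxy groups and the twisted 4-silyloxy group) and elimination returns the amine, so that the carbinol and the terminal methylene are installed together; the carbinol centre forms racemic, which is what a meso ether needs.

Step 3
Reactants: 4 racemic methyl 2-{hydroxy[3,5-dimethoxy-4-(triisopropylsilyloxy)phenyl]methyl}prop-2-enoate (two molecules, one of them activated in the flask)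
Product: 6 meso (R,S) bis{1-[3,5-dimethoxy-4-(triisopropylsilyloxy)phenyl]-2-(methoxycarbonyl)prop-2-enyl} ether, via tert-butyl carbonate 5 (not isolated)
Conditions: Boc2O (0.5 equiv), DMAP (5 mol %), CH2Cl2, 0 °C to rt; then DABCO (20 mol %), rt; chromatography
Reagents that add atoms: none
Why: Lewis-base-catalysed allylic substitution of a Morita–Baylis–Hillman carbonate (SN2'–SN2'), in which half of 4 becomes carbonate 5, DABCO adds to its acrylate and expels tert-butyl carbonate (CO2 plus tert-butoxide, which deprotonates the remaining 4), and the alkoxide attacks the allyl-ammonium ion in a second SN2' step that restores the terminal methylene and puts the oxygen on the benzylic carbon, so the branched ether should form without the allylic transposition that a cationic etherification would risk; the new C–O stereocentre is created without facial bias, so meso 6 should form side by side with its racemic (R,R/S,S) diastereomer, from which it is separated by chromatography and recognised as the isomer that cannot be resolved on a chiral stationary phase.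

Step 4
Reactants: 6 meso (R,S) bis{1-[3,5-dimethoxy-4-(triisopropylsilyloxy)phenyl]-2-(methoxycarbonyl)prop-2-enyl} ether
Product: 7 meso (R,S) bis{1-[3,5-dimethoxy-4-(triisopropylsilyloxy)phenyl]-2-(hydroxymethyl)prop-2-enyl} ether
Conditions: i-Bu2AlH (5 equiv), CH2Cl2, −78 °C; aq. potassium sodium tartrate
Reagents that add atoms: none
Why: Hydride reduction of the two α-methylene esters (1,2-reduction by diisobutylaluminium hydride at low temperature, routine for Morita–Baylis–Hillman esters) should give the bis-allylic diol without touching the aryl silyl ethers, the ether linkage or the two carbinol stereocentres.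

Step 5
Reactants: 7 meso (R,S) bis{1-[3,5-dimethoxy-4-(triisopropylsilyloxy)phenyl]-2-(hydroxymethyl)prop-2-enyl} ether
Product: 8 meso (R,S) bis{1-[3,5-dimethoxy-4-(triisopropylsilyloxy)phenyl]-2-[(tert-butyldimethylsilyloxy)methyl]prop-2-enyl} ether
Conditions: TBSCl, imidazole, DMF, 0 °C to rt
Reagents that add atoms: tert-butyldimethylsilyl chloride (TBSCl), CC(C)(C)[Si](C)(C)Cl
Why: Silylation of the two primary allylic alcohols (substitution at silicon) gives non-coordinating, fluoride-labile ethers that cannot chelate the ruthenium alkylidene of step 6, and no stereocentre is affected.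

Step 6
Reactants: 8 meso (R,S) bis{1-[3,5-dimethoxy-4-(triisopropylsilyloxy)phenyl]-2-[(tert-butyldimethylsilyloxy)methyl]prop-2-enyl} ether
Product: 9 cis-2,5-bis[3,5-dimethoxy-4-(triisopropylsilyloxy)phenyl]-3,4-bis[(tert-butyldimethylsilyloxy)methyl]-2,5-dihydrofuran (meso)
Conditions: RuCl2[1,3-bis(2-methylphenyl)imidazolidin-2-ylidene](=CH-C6H4-2-OiPr) (second-generation Hoveyda–Grubbs type, N-o-tolyl carbene; 2 × 5 mol %), 1,4-benzoquinone (10 mol %), toluene (0.01 M), 60–80 °C, Ar sparge
Reagents that add atoms: none
Why: Ring-closing olefin metathesis: the catalyst loads onto one 1,1-disubstituted alkene to give a disubstituted ruthenium alkylidene, which undergoes [2+2] addition to the second alkene held close by the C2–O1–C5 tether, and cycloreversion of the ruthenacyclobutane releases the C3=C4 alkene while the Ru=CH2 fragment carries the chain with loss of ethylene. The closest known reaction type is the ring-closing metathesis of 2,2'-disubstituted diallyl ethers, malonates and sulfonamides to tetrasubstituted five-membered cycloalkenes, the task for which second-generation catalysts with N-o-tolyl carbenes were developed. The 2,5-dihydrofuran is closed as a five-membered ring by intramolecular alkylidene–alkene metathesis, the new bond being the endocyclic C3=C4 double bond. No stereocentre is created: C2 and C5 are untouched, so the R,S (meso) configuration of 8 is carried over as the cis-2,5 relation of 9. The step needs ring closure to beat intermolecular metathesis and hydride-induced alkene migration; the first is secured by the reluctance of 1,1-disubstituted alkenes to homodimerise and by the short tether with its two branched carbons, the second by the non-coordinating silyl ethers, 1,4-benzoquinone as hydride scavenger and removal of ethylene by argon sparging.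

Step 7
Reactants: 9 cis-2,5-bis[3,5-dimethoxy-4-(triisopropylsilyloxy)phenyl]-3,4-bis[(tert-butyldimethylsilyloxy)methyl]-2,5-dihydrofuran (meso)
Product: 10 all-cis 2,5-bis[3,5-dimethoxy-4-(triisopropylsilyloxy)phenyl]-3,4-bis[(tert-butyldimethylsilyloxy)methyl]tetrahydrofuran (meso)
Conditions: [Ir(cod)(PCy3)(py)]PF6 (10 mol %), H2 (1–10 bar), CH2Cl2, rt
Reagents that add atoms: none
Why: Homogeneous hydrogenation with the cationic iridium complex, a catalyst type known to reduce tetrasubstituted alkenes and to spare benzylic C–O bonds that Pd/C would cleave, should add both hydrogens syn to the face of the C3=C4 bond opposite the two cis aryl groups, which sets C3 and C4 together and places both silyloxymethyl arms cis to the aryl groups (all-cis, meso).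

Step 8
Reactants: 10 all-cis 2,5-bis[3,5-dimethoxy-4-(triisopropylsilyloxy)phenyl]-3,4-bis[(tert-butyldimethylsilyloxy)methyl]tetrahydrofuran (meso)
Product: 11 all-cis [2,5-bis(4-hydroxy-3,5-dimethoxyphenyl)tetrahydrofuran-3,4-diyl]dimethanol (meso; 2R,3R,4S,5S), the target CNP0170897.3
Conditions: TBAF, AcOH (1:1, 6 equiv), THF, 0 °C to rt
Reagents that add atoms: none
Why: Fluoride-induced desilylation should cleave the two aryl triisopropylsilyl and the two alkyl tert-butyldimethylsilyl ethers in one operation, acetic acid buffering the medium so that no free phenoxide can open or epimerise the benzylic ether through a quinone methide, and the four stereocentres are untouched.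

Compound list
1 | syringaldehyde (4-hydroxy-3,5-dimethoxybenzaldehyde) | COc1cc(C=O)cc(OC)c1O | starting material
2 | 3,5-dimethoxy-4-(triisopropylsilyloxy)benzaldehyde | COc1cc(C=O)cc(OC)c1O[Si](C(C)C)(C(C)C)C(C)C | intermediate
3 | methyl acrylate | C=CC(=O)OC | starting material
4 | racemic methyl 2-{hydroxy[3,5-dimethoxy-4-(triisopropylsilyloxy)phenyl]methyl}prop-2-enoate | C=C(C(=O)OC)C(O)c1cc(OC)c(O[Si](C(C)C)(C(C)C)C(C)C)c(OC)c1 | intermediate
5 | racemic methyl 2-{(tert-butoxycarbonyloxy)[3,5-dimethoxy-4-(triisopropylsilyloxy)phenyl]methyl}prop-2-enoate (tert-butyl carbonate of 4, not isolated) | C=C(C(=O)OC)C(OC(=O)OC(C)(C)C)c1cc(OC)c(O[Si](C(C)C)(C(C)C)C(C)C)c(OC)c1 | intermediate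
6 | meso (R,S) bis{1-[3,5-dimethoxy-4-(triisopropylsilyloxy)phenyl]-2-(methoxycarbonyl)prop-2-enyl} ether | C=C(C(=O)OC)[C@H](c1cc(OC)c(O[Si](C(C)C)(C(C)C)C(C)C)c(OC)c1)O[C@H](c1cc(OC)c(O[Si](C(C)C)(C(C)C)C(C)C)c(OC)c1)C(=C)C(=O)OC | intermediate
7 | meso (R,S) bis{1-[3,5-dimethoxy-4-(triisopropylsilyloxy)phenyl]-2-(hydroxymethyl)prop-2-enyl} ether | C=C(CO)[C@H](c1cc(OC)c(O[Si](C(C)C)(C(C)C)C(C)C)c(OC)c1)O[C@H](c1cc(OC)c(O[Si](C(C)C)(C(C)C)C(C)C)c(OC)c1)C(=C)CO | intermediate
8 | meso (R,S) bis{1-[3,5-dimethoxy-4-(triisopropylsilyloxy)phenyl]-2-[(tert-butyldimethylsilyloxy)methyl]prop-2-enyl} ether | C=C(CO[Si](C)(C)C(C)(C)C)[C@H](c1cc(OC)c(O[Si](C(C)C)(C(C)C)C(C)C)c(OC)c1)O[C@H](c1cc(OC)c(O[Si](C(C)C)(C(C)C)C(C)C)c(OC)c1)C(=C)CO[Si](C)(C)C(C)(C)C | intermediate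
9 | cis-2,5-bis[3,5-dimethoxy-4-(triisopropylsilyloxy)phenyl]-3,4-bis[(tert-butyldimethylsilyloxy)methyl]-2,5-dihydrofuran (meso) | COc1cc([C@H]2O[C@@H](c3cc(OC)c(O[Si](C(C)C)(C(C)C)C(C)C)c(OC)c3)C(CO[Si](C)(C)C(C)(C)C)=C2CO[Si](C)(C)C(C)(C)C)cc(OC)c1O[Si](C(C)C)(C(C)C)C(C)C | intermediate
10 | all-cis 2,5-bis[3,5-dimethoxy-4-(triisopropylsilyloxy)phenyl]-3,4-bis[(tert-butyldimethylsilyloxy)methyl]tetrahydrofuran (meso) | COc1cc([C@H]2O[C@@H](c3cc(OC)c(O[Si](C(C)C)(C(C)C)C(C)C)c(OC)c3)[C@@H](CO[Si](C)(C)C(C)(C)C)[C@H]2CO[Si](C)(C)C(C)(C)C)cc(OC)c1O[Si](C(C)C)(C(C)C)C(C)C | intermediate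
11 | all-cis [2,5-bis(4-hydroxy-3,5-dimethoxyphenyl)tetrahydrofuran-3,4-diyl]dimethanol (meso; 2R,3R,4S,5S), CNP0170897.3 | COc1cc([C@H]2O[C@@H](c3cc(OC)c(O)c(OC)c3)[C@@H](CO)[C@H]2CO)cc(OC)c1O | target

Total step count: 8. Longest linear sequence: 8 steps (1 to 11; both halves of 6 come from the same intermediate 4).

Steps most likely to fail

Step 6 (key step). Formation of the tetrasubstituted ruthenacyclobutane between two branched, silyloxymethyl-bearing alkenes may be slower than catalyst decomposition, so that ring closure stalls, and ruthenium hydride species may move the double bonds toward enol ether positions. The fallback gives up the metathesis and reaches the saturated ring by furan hydrogenation; it sets out from 2 and comes back at 10, so the metathesis and the alkene hydrogenation are both bypassed. Homologation of 2 with ethyl diazoacetate and catalytic NbCl5 (Roskamp reaction) gives the β-keto ester ethyl 3-aryl-3-oxopropanoate F1. Oxidative enolate dimerisation (NaH, then I2, THF) gives the diethyl 2,3-diaroylsuccinate F2 as a diastereomer mixture. Paal–Knorr cyclodehydration (TsOH, toluene, reflux) converges both diastereomers on the diethyl 2,5-diarylfuran-3,4-dicarboxylate F3. Reduction with diisobutylaluminium hydride gives the furan-3,4-dimethanol F4, which is silylated (TBSCl, imidazole) to the bis(silyl ether) F5. Hydrogenation over Rh/Al2O3 under pressure delivers all four hydrogens to one face of the furan and should give the all-cis tetrahydrofuran 10.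

Step 3. The ether bond forms with no control over the relative configuration of the two carbinol carbons, so the meso and racemic ethers arise together and may co-elute. The hindered secondary alkoxide may also capture the allyl-ammonium ion so slowly that 1,3-transposition to the cinnamyl isomer or capping by tert-butoxide competes. The fallback replaces statistical coupling by catalyst control; it sets out from 4 and comes back at 6. Racemic 4 is resolved by lipase-catalysed transesterification (Burkholderia cepacia lipase, vinyl acetate, MTBE) into the unreacted alcohol enantiomer F6 and the acetate of its antipode F7, which is set aside or deacetylated enzymatically and recycled. A second portion of racemic 4 is converted fully into carbonate 5 (Boc2O, DMAP), which is isolated. F6 and 5 are then joined under a dimeric cinchona alkaloid Lewis base, (DHQD)2PHAL or its pseudoenantiomer (DHQ)2PHAL. In this asymmetric variant of the same allylic substitution the chiral ammonium ion dictates the face of alkoxide capture, and the catalyst is chosen so that the new centre is opposite in configuration to that of F6, which should give meso 6 directly.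

Step 7. Hydrogen uptake at the tetrasubstituted alkene, flanked by two silyloxymethyl groups and two aryl-bearing carbons, may be too slow. That would leave time for acid released by the cationic iridium hydride to ionise the benzylic, allylic C–O bonds (loss of the cis-2,5 relation) or for the alkene to migrate. The fallback inverts the order of the last two operations and relies on hydroxyl direction instead of an undirected approach; it sets out from 9 and comes back at 11. Buffered desilylation (TBAF, AcOH, THF) gives the cis-2,5-bis(4-hydroxy-3,5-dimethoxyphenyl)-3,4-bis(hydroxymethyl)-2,5-dihydrofuran F8. The allylic hydroxyl groups of F8 then bind a cationic catalyst, [Rh(nbd)(dppb)]BF4 or [Ir(cod)(PCy3)(py)]PF6, under H2 in CH2Cl2–MeOH, and bring the metal hydride to the hindered alkene. The two aryl groups still block one face, so hydrogen should again arrive anti to them and give 11.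

Further compounds
F1 | step 6 | ethyl 3-[3,5-dimethoxy-4-(triisopropylsilyloxy)phenyl]-3-oxopropanoate | CCOC(=O)CC(=O)c1cc(OC)c(O[Si](C(C)C)(C(C)C)C(C)C)c(OC)c1
F2 | step 6 | diethyl 2,3-bis[3,5-dimethoxy-4-(triisopropylsilyloxy)benzoyl]butanedioate (diastereomer mixture) | CCOC(=O)C(C(=O)c1cc(OC)c(O[Si](C(C)C)(C(C)C)C(C)C)c(OC)c1)C(C(=O)c1cc(OC)c(O[Si](C(C)C)(C(C)C)C(C)C)c(OC)c1)C(=O)OCC
F3 | step 6 | diethyl 2,5-bis[3,5-dimethoxy-4-(triisopropylsilyloxy)phenyl]furan-3,4-dicarboxylate | CCOC(=O)c1c(-c2cc(OC)c(O[Si](C(C)C)(C(C)C)C(C)C)c(OC)c2)oc(-c2cc(OC)c(O[Si](C(C)C)(C(C)C)C(C)C)c(OC)c2)c1C(=O)OCC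
F4 | step 6 | {2,5-bis[3,5-dimethoxy-4-(triisopropylsilyloxy)phenyl]furan-3,4-diyl}dimethanol | OCc1c(-c2cc(OC)c(O[Si](C(C)C)(C(C)C)C(C)C)c(OC)c2)oc(-c2cc(OC)c(O[Si](C(C)C)(C(C)C)C(C)C)c(OC)c2)c1CO
F5 | step 6 | 2,5-bis[3,5-dimethoxy-4-(triisopropylsilyloxy)phenyl]-3,4-bis[(tert-butyldimethylsilyloxy)methyl]furan | CC(C)(C)[Si](C)(C)OCc1c(-c2cc(OC)c(O[Si](C(C)C)(C(C)C)C(C)C)c(OC)c2)oc(-c2cc(OC)c(O[Si](C(C)C)(C(C)C)C(C)C)c(OC)c2)c1CO[Si](C)(C)C(C)(C)C
F6 | step 3 | (S)-methyl 2-{hydroxy[3,5-dimethoxy-4-(triisopropylsilyloxy)phenyl]methyl}prop-2-enoate | C=C(C(=O)OC)[C@H](c1cc(OC)c(O[Si](C(C)C)(C(C)C)C(C)C)c(OC)c1)O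
F7 | step 3 | (R)-methyl 2-{acetoxy[3,5-dimethoxy-4-(triisopropylsilyloxy)phenyl]methyl}prop-2-enoate | C=C(C(=O)OC)[C@@H](c1cc(OC)c(O[Si](C(C)C)(C(C)C)C(C)C)c(OC)c1)OC(C)=O
F8 | step 7 | cis-2,5-bis(4-hydroxy-3,5-dimethoxyphenyl)-3,4-bis(hydroxymethyl)-2,5-dihydrofuran (meso) | COc1cc([C@H]2O[C@@H](c3cc(OC)c(O)c(OC)c3)C(CO)=C2CO)cc(OC)c1O
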